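**Retrosynthetic overview**
1. Target 25 ⇐ 24: the hydroxy-lactam is made last, by NH3 on the macrocyclic γ-keto β-keto ester.
2. 24 ⇐ 22: one-pot cascade in the biosynthetic order: phenol O→C6 closure of the 13-membered paracyclophane (23), then intramolecular Diels–Alder of the C4=C5 enone with the pendant (13E,15Z)-triene (rings B and C).
3. 22 ⇐ 15 + 20 (C2 alkylation); 15 ⇐ 12 + 13 (reduction/HWE); the triene of 12 comes from ketone 4 by C1, C2 and C3 olefinations.
4. Ring A with C6, C7, C8, C10 ⇐ L-proline desymmetrising anti-aldol of meso ketone 1 with ethyl glyoxylate 2.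
5. Ring order: A (bought) → paracyclophane → B and C together → γ-lactam.

Assumption and convention: cis-3,5-dimethylcyclohexanone is bought as the pure meso isomer, and the natural C2/Cb lactam configuration is taken to be the thermodynamically preferred one inside the cyclophane. Locants for late intermediates follow the polyketide chain: C1 ester/lactam C=O, C3 ketone, C6 O-bearing, C7–C12 ring A, C13–C18 triene; Ca = CH2 on C2, Cb = ketone/hemiaminal carbon, Cc = benzylic CH2.

**Step 1**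
Reactants: 1 cis-3,5-dimethylcyclohexanone; 2 ethyl glyoxylate
Product: 3 ethyl (2R)-2-[(1S,2S,4R)-2,4-dimethyl-6-oxocyclohexyl]-2-hydroxyacetate
Conditions: L-proline (20 mol%), DMSO, rt (2 freshly cracked)
Reagents that add atoms: none
Why: Proline enamine direct aldol (List–Barbas type) that desymmetrises the meso ketone: the hydrogen-bonded chair transition state gives the anti (ring S, carbinol R) adduct, and the catalyst's facial preference is matched with attack trans to the neighbouring methyl on only one of the two enantiotopic α-carbons, so C6, C7, C8 and C10 are fixed together.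

**Step 2**
Reactants: 3 ethyl (2R)-2-[(1S,2S,4R)-2,4-dimethyl-6-oxocyclohexyl]-2-hydroxyacetate
Product: 4 ethyl (2R)-2-[(tert-butyldimethylsilyl)oxy]-2-[(1S,2S,4R)-2,4-dimethyl-6-oxocyclohexyl]acetate
Conditions: TBSCl, imidazole, DMAP (cat.), DMF, rt → 40 °C
Reagents that add atoms: tert-butyldimethylsilyl chloride, CC(C)(C)[Si](C)(C)Cl
Why: Silyl ether formation blocks retro-aldol and alkoxide chemistry in the basic ylide steps ahead and touches no stereocentre.

**Step 3**
Reactants: 4 ethyl (2R)-2-[(tert-butyldimethylsilyl)oxy]-2-[(1S,2S,4R)-2,4-dimethyl-6-oxocyclohexyl]acetate; 5 (methoxymethyl)triphenylphosphonium chloride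
Product: 7 ethyl (2R)-2-[(tert-butyldimethylsilyl)oxy]-2-[(1R,2R,4R,6S)-2-formyl-4,6-dimethylcyclohexyl]acetate, via methyl enol ether 6 (not isolated)
Conditions: 5, KHMDS, THF, 0 °C → rt; then 1 M HCl, THF, rt; then DBU (cat.), CH2Cl2, rt; minor C12 epimer separated and re-equilibrated
Reagents that add atoms: water, O
Why: Wittig methoxymethylenation and enol ether hydrolysis give the one-carbon-homologated aldehyde, and C12 is set by base equilibration to the all-equatorial epimer (expected about 4:1, hence the recycling).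

**Step 4**
Reactants: 7 ethyl (2R)-2-[(tert-butyldimethylsilyl)oxy]-2-[(1R,2R,4R,6S)-2-formyl-4,6-dimethylcyclohexyl]acetate; 8 (triphenylphosphoranylidene)acetaldehyde
Product: 9 ethyl (2R)-2-[(tert-butyldimethylsilyl)oxy]-2-{(1R,2S,4R,6S)-2,4-dimethyl-6-[(1E)-3-oxoprop-1-en-1-yl]cyclohexyl}acetate
Conditions: toluene, 80 °C
Reagents that add atoms: none
Why: Wittig reaction of a stabilised ylide gives the (13E)-enal and does not touch the non-enolisable C12 centre under these neutral conditions.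

**Step 5**
Reactants: 9 ethyl (2R)-2-[(tert-butyldimethylsilyl)oxy]-2-{(1R,2S,4R,6S)-2,4-dimethyl-6-[(1E)-3-oxoprop-1-en-1-yl]cyclohexyl}acetate; 10 allyl(diphenyl)phosphine
Product: 12 ethyl (2R)-2-[(tert-butyldimethylsilyl)oxy]-2-{(1R,2S,4R,6S)-2-[(1E,3Z)-hexa-1,3,5-trien-1-yl]-4,6-dimethylcyclohexyl}acetate, via erythro β-oxido phosphine adduct 11 (not isolated)
Conditions: 10, t-BuLi, THF, −78 → 0 °C; Ti(OiPr)4, −78 °C; 9, −78 → 0 °C; then MeI, 0 °C → rt
Reagents that add atoms: none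
Why: Yamamoto Z-selective diene synthesis: the α-phosphinoallyl titanate adds 1,2 to the aldehyde (the ester is inert) to give the erythro adduct, and P-methylation triggers a Wittig-type syn-elimination that sets the 15Z alkene next to the terminal vinyl group.

**Step 6**
Reactants: 12 ethyl (2R)-2-[(tert-butyldimethylsilyl)oxy]-2-{(1R,2S,4R,6S)-2-[(1E,3Z)-hexa-1,3,5-trien-1-yl]-4,6-dimethylcyclohexyl}acetate; 13 ethyl 4-(diethoxyphosphoryl)-3-oxobutanoate
Product: 15 ethyl (4E,6S)-6-[(tert-butyldimethylsilyl)oxy]-6-{(1R,2S,4R,6S)-2-[(1E,3Z)-hexa-1,3,5-trien-1-yl]-4,6-dimethylcyclohexyl}-3-oxohex-4-enoate, via α-silyloxy aldehyde 14 (not isolated)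
Conditions: DIBAL-H (1.1 equiv), toluene, −78 °C; then dilithio-13 (13, LDA 2.1 equiv, THF), −78 → 0 °C; aq NH4Cl
Reagents that add atoms: none
Why: One-pot partial ester reduction and Horner–Wadsworth–Emmons olefination: the aluminium hemiacetal releases aldehyde 14 only as the γ-carbanion of the phosphonate dianion traps it, giving the (4E)-enone without C6 epimerisation (the descriptor changes from R to S by priority only).

**Step 7**
Reactants: 16 (4-bromophenoxy)(tert-butyl)dimethylsilane; 17 epichlorohydrin (racemic)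
Product: 19 1-{4-[(tert-butyldimethylsilyl)oxy]phenyl}-3-chloropropan-2-ol (racemic), via arylmagnesium bromide 18 (not isolated)
Conditions: Mg, THF, rt; then CuI (10 mol%), 17, −30 → 0 °C; aq NH4Cl
Reagents that add atoms: none
Why: Grignard formation followed by copper-catalysed epoxide opening at the terminal carbon gives the chlorohydrin, and its stereocentre is removed in the next step.

**Step 8**
Reactants: 19 1-{4-[(tert-butyldimethylsilyl)oxy]phenyl}-3-chloropropan-2-ol
Product: 20 1-{4-[(tert-butyldimethylsilyl)oxy]phenyl}-3-chloropropan-2-one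
Conditions: Dess–Martin periodinane, CH2Cl2, rt
Reagents that add atoms: none
Why: Dess–Martin oxidation converts the secondary alcohol to the α-chloroketone under neutral conditions that the aryl silyl ether survives.

**Step 9**
Reactants: 15 ethyl (4E,6S)-6-[(tert-butyldimethylsilyl)oxy]-6-{(1R,2S,4R,6S)-2-[(1E,3Z)-hexa-1,3,5-trien-1-yl]-4,6-dimethylcyclohexyl}-3-oxohex-4-enoate; 20 1-{4-[(tert-butyldimethylsilyl)oxy]phenyl}-3-chloropropan-2-one
Product: 21 ethyl (4E,6S)-6-[(tert-butyldimethylsilyl)oxy]-2-(3-{4-[(tert-butyldimethylsilyl)oxy]phenyl}-2-oxopropyl)-6-{(1R,2S,4R,6S)-2-[(1E,3Z)-hexa-1,3,5-trien-1-yl]-4,6-dimethylcyclohexyl}-3-oxohex-4-enoate (C2 epimers)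
Conditions: NaH (1.05 equiv), THF, 0 °C; then 20, NaI (cat.), 0 °C → rt
Reagents that add atoms: none
Why: C-alkylation of the β-keto ester enolate by the Finkelstein-activated α-haloketone (SN2) joins the tyrosine-type unit; the new C2 centre is epimerisable and is settled in step 12.

**Step 10**
Reactants: 21 ethyl (4E,6S)-6-[(tert-butyldimethylsilyl)oxy]-2-(3-{4-[(tert-butyldimethylsilyl)oxy]phenyl}-2-oxopropyl)-6-{(1R,2S,4R,6S)-2-[(1E,3Z)-hexa-1,3,5-trien-1-yl]-4,6-dimethylcyclohexyl}-3-oxohex-4-enoate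
Product: 22 ethyl (4E,6S)-6-hydroxy-2-[3-(4-hydroxyphenyl)-2-oxopropyl]-6-{(1R,2S,4R,6S)-2-[(1E,3Z)-hexa-1,3,5-trien-1-yl]-4,6-dimethylcyclohexyl}-3-oxohex-4-enoate (C2 epimers)
Conditions: HF·pyridine, THF/pyridine, 0 °C → rt
Reagents that add atoms: none
Why: Fluoride-mediated desilylation frees the phenol and the C6 carbinol in one operation, and the buffered acidic medium avoids base-induced aldol closure of the 1,4-diketone and leaves the Z-triene and enone intact.

**Step 11**
Reactants: 22 ethyl (4E,6S)-6-hydroxy-2-[3-(4-hydroxyphenyl)-2-oxopropyl]-6-{(1R,2S,4R,6S)-2-[(1E,3Z)-hexa-1,3,5-trien-1-yl]-4,6-dimethylcyclohexyl}-3-oxohex-4-enoate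
Product: 24 macrocyclic decahydrofluorene keto ester (target skeleton with the C1 ethyl ester and the Cb ketone in place of the lactam; 4S,5S,6S,7R,8S,10R,12S,13S,16R; C2 epimers), via 13-membered cyclophane 23 (not isolated)
Conditions: PPh3, DIAD (premixed, 0 °C), 22 by syringe pump, toluene (1 mM), 0 °C → rt; then 70 °C, BHT
Reagents that add atoms: none
Why: Intramolecular Mitsunobu etherification (SN2 with inversion, 6S → 6R in 23) closes the paracyclophane first, as in the biosynthesis, and the ring-held C4=C5 enone then undergoes an intramolecular Diels–Alder with the 13E,15Z-diene through the acyl-endo transition state, in which the bridge forces O and C4 cis on the new cyclopentane, the endo mode gives the trans B/C fusion (C5, C13) and the "inside" Z-vinyl group ends trans to both the C4 acyl and C12 (C4, C16).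

**Step 12**
Reactants: 24 macrocyclic decahydrofluorene keto ester
Product: 25 target (2S,4S,5S,6S,7R,8S,10R,12S,13S,16R,bS)
Conditions: NH3 (7 M in MeOH)/H2O, sealed tube, 100 °C
Reagents that add atoms: ammonia, N
Why: Ammonia adds to the Cb ketone and the resulting amino-carbinol lactamises onto the ester (aminolysis with hemiaminal formation); C2 (via the enol) and Cb (via ring–chain tautomerism) settle under thermodynamic control as the cis-bridged hydroxy-lactam that the cyclophane requires, and the same ring strain disfavours Paal–Knorr pyrrole formation.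

**Compound list**
1 | cis-3,5-dimethylcyclohexanone (meso, 3R,5S) | O=C1C[C@H](C)C[C@H](C)C1 | starting material
2 | ethyl glyoxylate | CCOC(=O)C=O | starting material
3 | ethyl (2R)-2-[(1S,2S,4R)-2,4-dimethyl-6-oxocyclohexyl]-2-hydroxyacetate | O=C1C[C@H](C)C[C@H](C)[C@H]1[C@@H](O)C(=O)OCC | intermediate
4 | ethyl (2R)-2-[(tert-butyldimethylsilyl)oxy]-2-[(1S,2S,4R)-2,4-dimethyl-6-oxocyclohexyl]acetate | O=C1C[C@H](C)C[C@H](C)[C@H]1[C@@H](O[Si](C)(C)C(C)(C)C)C(=O)OCC | intermediate
5 | (methoxymethyl)triphenylphosphonium chloride | COC[P+](c1ccccc1)(c1ccccc1)c1ccccc1.[Cl-] | starting material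
6 | ethyl (2R)-2-[(tert-butyldimethylsilyl)oxy]-2-[(1R,4R,6S)-2-(methoxymethylidene)-4,6-dimethylcyclohexyl]acetate (E/Z mixture) | COC=C1C[C@H](C)C[C@H](C)[C@H]1[C@@H](O[Si](C)(C)C(C)(C)C)C(=O)OCC | intermediate
7 | ethyl (2R)-2-[(tert-butyldimethylsilyl)oxy]-2-[(1R,2R,4R,6S)-2-formyl-4,6-dimethylcyclohexyl]acetate | O=C[C@@H]1C[C@H](C)C[C@H](C)[C@H]1[C@@H](O[Si](C)(C)C(C)(C)C)C(=O)OCC | intermediate
8 | (triphenylphosphoranylidene)acetaldehyde | O=CC=P(c1ccccc1)(c1ccccc1)c1ccccc1 | starting material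
9 | ethyl (2R)-2-[(tert-butyldimethylsilyl)oxy]-2-{(1R,2S,4R,6S)-2,4-dimethyl-6-[(1E)-3-oxoprop-1-en-1-yl]cyclohexyl}acetate | O=C/C=C/[C@@H]1C[C@H](C)C[C@H](C)[C@H]1[C@@H](O[Si](C)(C)C(C)(C)C)C(=O)OCC | intermediate
10 | allyl(diphenyl)phosphine | C=CCP(c1ccccc1)c1ccccc1 | starting material
11 | ethyl (2R)-2-[(tert-butyldimethylsilyl)oxy]-2-{(1R,2S,4R,6S)-2-[(1E)-4-(diphenylphosphanyl)-3-hydroxyhexa-1,5-dien-1-yl]-4,6-dimethylcyclohexyl}acetate (erythro at the two new centres, both carbinol epimers; present as its titanium alkoxide, drawn as the alcohol) | C=CC(P(c1ccccc1)c1ccccc1)C(O)/C=C/[C@@H]1C[C@H](C)C[C@H](C)[C@H]1[C@@H](O[Si](C)(C)C(C)(C)C)C(=O)OCC | intermediate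
12 | ethyl (2R)-2-[(tert-butyldimethylsilyl)oxy]-2-{(1R,2S,4R,6S)-2-[(1E,3Z)-hexa-1,3,5-trien-1-yl]-4,6-dimethylcyclohexyl}acetate | C=C/C=C\C=C\[C@@H]1C[C@H](C)C[C@H](C)[C@H]1[C@@H](O[Si](C)(C)C(C)(C)C)C(=O)OCC | intermediate
13 | ethyl 4-(diethoxyphosphoryl)-3-oxobutanoate | CCOC(=O)CC(=O)CP(=O)(OCC)OCC | starting material
14 | (2R)-2-[(tert-butyldimethylsilyl)oxy]-2-{(1R,2S,4R,6S)-2-[(1E,3Z)-hexa-1,3,5-trien-1-yl]-4,6-dimethylcyclohexyl}acetaldehyde | C=C/C=C\C=C\[C@@H]1C[C@H](C)C[C@H](C)[C@H]1[C@@H](O[Si](C)(C)C(C)(C)C)C=O | intermediate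
15 | ethyl (4E,6S)-6-[(tert-butyldimethylsilyl)oxy]-6-{(1R,2S,4R,6S)-2-[(1E,3Z)-hexa-1,3,5-trien-1-yl]-4,6-dimethylcyclohexyl}-3-oxohex-4-enoate | C=C/C=C\C=C\[C@@H]1C[C@H](C)C[C@H](C)[C@H]1[C@@H](O[Si](C)(C)C(C)(C)C)/C=C/C(=O)CC(=O)OCC | intermediate
16 | (4-bromophenoxy)(tert-butyl)dimethylsilane | CC(C)(C)[Si](C)(C)Oc1ccc(Br)cc1 | starting material
17 | epichlorohydrin, 2-(chloromethyl)oxirane (racemic) | ClCC1CO1 | starting material
18 | {4-[(tert-butyldimethylsilyl)oxy]phenyl}magnesium bromide | CC(C)(C)[Si](C)(C)Oc1ccc([Mg]Br)cc1 | intermediate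
19 | 1-{4-[(tert-butyldimethylsilyl)oxy]phenyl}-3-chloropropan-2-ol (racemic) | CC(C)(C)[Si](C)(C)Oc1ccc(CC(O)CCl)cc1 | intermediate
20 | 1-{4-[(tert-butyldimethylsilyl)oxy]phenyl}-3-chloropropan-2-one | CC(C)(C)[Si](C)(C)Oc1ccc(CC(=O)CCl)cc1 | intermediate
21 | ethyl (4E,6S)-6-[(tert-butyldimethylsilyl)oxy]-2-(3-{4-[(tert-butyldimethylsilyl)oxy]phenyl}-2-oxopropyl)-6-{(1R,2S,4R,6S)-2-[(1E,3Z)-hexa-1,3,5-trien-1-yl]-4,6-dimethylcyclohexyl}-3-oxohex-4-enoate (C2 epimers) | C=C/C=C\C=C\[C@@H]1C[C@H](C)C[C@H](C)[C@H]1[C@@H](O[Si](C)(C)C(C)(C)C)/C=C/C(=O)C(CC(=O)Cc1ccc(O[Si](C)(C)C(C)(C)C)cc1)C(=O)OCC | intermediate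
22 | ethyl (4E,6S)-6-hydroxy-2-[3-(4-hydroxyphenyl)-2-oxopropyl]-6-{(1R,2S,4R,6S)-2-[(1E,3Z)-hexa-1,3,5-trien-1-yl]-4,6-dimethylcyclohexyl}-3-oxohex-4-enoate (C2 epimers) | C=C/C=C\C=C\[C@@H]1C[C@H](C)C[C@H](C)[C@H]1[C@@H](O)/C=C/C(=O)C(CC(=O)Cc1ccc(O)cc1)C(=O)OCC | intermediate
23 | 13-membered paracyclophane keto ester: ring C6–O–(1,4-phenylene)–Cc–Cb(=O)–Ca–C2(CO2Et)–C3(=O)–C4=C5 (4E), 6R, with the (1R,2S,4R,6S)-2-[(1E,3Z)-hexa-1,3,5-trien-1-yl]-4,6-dimethylcyclohexyl group on C6 (C2 epimers) | C=C/C=C\C=C\[C@@H]1C[C@H](C)C[C@H](C)[C@H]1[C@H]2/C=C/C(=O)C(C(=O)OCC)CC(=O)Cc3ccc(O2)cc3 | intermediate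
24 | macrocyclic decahydrofluorene keto ester (6-5-6 tricycle inside the 13-membered aryl ether ring; C1 ethyl ester, Cb ketone; 4S,5S,6S,7R,8S,10R,12S,13S,16R; C2 epimers) | C=C[C@@H]1C=C[C@H]2[C@@H]3C[C@H](C)C[C@H](C)[C@H]3[C@@H]3Oc4ccc(cc4)CC(=O)CC(C(=O)OCC)C(=O)[C@@H]1[C@H]23 | intermediate
25 | target | C=C[C@@H]1C=C[C@H]2[C@@H]3C[C@H](C)C[C@H](C)[C@H]3[C@@H]3Oc4ccc(cc4)C[C@@]4(O)C[C@H](C(=O)N4)C(=O)[C@@H]1[C@H]23 | target

**Totals and risks**
Total step count: 12. Longest linear sequence: 10 (steps 1–6 and 9–12, from 1 to 25).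

Most likely to fail:

1. Step 11 (cyclophane closure and Diels–Alder). The SN2 closure of a strained [9]paracyclophane at a hindered allylic carbinol competes with elimination to the dienone, and the Z-diene cycloaddition must outrun 6π-electrocyclisation of the triene. Fallback, setting out from 22: the order of ring formation is reversed. Me2AlCl (CH2Cl2, −78 → 0 °C) promotes the open-chain intramolecular Diels–Alder first to give the tricyclic hydroxy-phenol ethyl 2-[3-(4-hydroxyphenyl)-2-oxopropyl]-3-oxopropanoate-substituted decahydrofluorenol F5 (6-hydroxyl still uninverted). The ether ring is then closed on this rigid, pre-organised cyclopentanol by Mitsunobu etherification with inversion at C6 (PPh3, DIAD, toluene, high dilution), which returns to the route at 24.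

2. Step 1 (desymmetrising aldol). The ketone is β-branched on both sides and may be a poor enamine donor. Fallback, setting out from 1: enantioselective deprotonation with a chiral lithium amide (lithium bis(1-phenylethyl)amide of the appropriate hand, LiCl, TMSCl in-situ quench, THF, −78 °C) gives (3S,5R)-3,5-dimethyl-1-[(trimethylsilyl)oxy]cyclohex-1-ene F1. MeLi regenerates the lithium enolate, which adds to 2 at −78 °C through a Zimmerman–Traxler chair (cyclic E-enolate gives anti, attack trans to the methyl), returning to the route at 3.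

3. Step 3 (homologation of the hindered, base-sensitive ketone). The basic ylide may enolise the ketone or eliminate silanol, and the C12 preference is only thermodynamic. Fallback, setting out from 4: non-basic Takai–Lombardo methylenation (Zn, CH2Br2, TiCl4) gives ethyl (2R)-2-[(tert-butyldimethylsilyl)oxy]-2-[(1R,2S,4R)-2,4-dimethyl-6-methylidenecyclohexyl]acetate F2. Hydroboration with 9-BBN gives the B-alkyl-9-borabicyclo[3.3.1]nonane adduct F3, and NaBO3 oxidation gives ethyl (2R)-2-[(tert-butyldimethylsilyl)oxy]-2-[(1R,4R,6S)-2-(hydroxymethyl)-4,6-dimethylcyclohexyl]acetate F4, which is oxidised at once (Dess–Martin periodinane) and equilibrated with DBU, returning to the route at 7.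

**Further compounds**
F1 | step 1 | (3S,5R)-3,5-dimethyl-1-[(trimethylsilyl)oxy]cyclohex-1-ene | C[Si](C)(C)OC1=C[C@@H](C)C[C@@H](C)C1
F2 | step 3 | ethyl (2R)-2-[(tert-butyldimethylsilyl)oxy]-2-[(1R,2S,4R)-2,4-dimethyl-6-methylidenecyclohexyl]acetate | C=C1C[C@H](C)C[C@H](C)[C@H]1[C@@H](O[Si](C)(C)C(C)(C)C)C(=O)OCC
F3 | step 3 | B-alkyl-9-borabicyclo[3.3.1]nonane adduct of F2 (boron on the new CH2; C12 epimers) | C(B1C2CCCC1CCC2)C1C[C@H](C)C[C@H](C)[C@H]1[C@@H](O[Si](C)(C)C(C)(C)C)C(=O)OCC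
F4 | step 3 | ethyl (2R)-2-[(tert-butyldimethylsilyl)oxy]-2-[(1R,4R,6S)-2-(hydroxymethyl)-4,6-dimethylcyclohexyl]acetate (C12 epimers) | OCC1C[C@H](C)C[C@H](C)[C@H]1[C@@H](O[Si](C)(C)C(C)(C)C)C(=O)OCC
F5 | step 11 | tricyclic hydroxy-phenol keto ester (decahydrofluorene with 6-OH of the uninverted configuration, open side chain on C4; C2 epimers) | C=C[C@@H]1C=C[C@H]2[C@@H]3C[C@H](C)C[C@H](C)[C@H]3[C@@H](O)[C@@H]2[C@H]1C(=O)C(CC(=O)Cc1ccc(O)cc1)C(=O)OCC
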